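The route rests on cutting ring B's pyrrole at N1'–C2' and N1'–C7a', so that the crowded C4–N1' bond between ring A and ring B is never made by arylation: it is already present as the C4 amine of ring A. Heating this amine with 6,7-dihydrobenzofuran-4(5H)-one swaps the furan oxygen for nitrogen and delivers ring B as a 4-oxo-tetrahydroindole in one operation. The feature exploited is that ring B's bromines lie at C2' and C5', the pyrrole α-carbon and the ketone α-carbon of that partly saturated bicycle. The precursor is 3,5-dibromo-7-methoxy-1-tosylindol-4-amine, with both ring A bromines and the N1 sulfonyl group in place.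

Key step: step 4

Numbering: ring A is the 7-methoxyindole unit (N1 to C7a); ring B is the indole unit attached through N1' (primed atoms, also used for its partly saturated precursors).

Assumption: the target SMILES carries no stereodescriptor; rotation about the C4–N1' bond is expected to be hindered, and the route gives both rotamers (the racemate) without control.

Step 1
Reactants: 1 4-bromo-7-methoxy-1H-indole
Product: 3 7-methoxy-1H-indol-4-amine, via N-diphenylmethylidene imine 2 (not isolated)
Conditions: Ph2C=NH (1.2 equiv), Pd2(dba)3 (2 mol %), XPhos (8 mol %), LiN(SiMe3)2 (2.3 equiv), THF, 65 °C; then 1 M HCl aq, THF, rt; NaHCO3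
Reagents that add atoms: benzophenone imine, N=C(c1ccccc1)c1ccccc1
Why: Buchwald–Hartwig amination with benzophenone imine as ammonia surrogate: LiN(SiMe3)2 holds N1 as its lithium salt (shielded from N-arylation by the 7-methoxy group) while palladium couples the imine nitrogen at C4–Br, and dilute acid then hydrolyses imine 2 to the primary amine.

Step 2
Reactants: 3 7-methoxy-1H-indol-4-amine
Product: 4 3,5-dibromo-7-methoxy-1H-indol-4-amine
Conditions: NBS (2.0 equiv), THF, −78 to −30 °C, dark
Reagents that add atoms: N-bromosuccinimide, O=C1CCC(=O)N1Br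
Why: Electrophilic aromatic bromination run while N1–H and the C4 amine are both free, so that C3 (the indole β-carbon) and C5 (the only open ortho/para position of the aniline, since para C7 carries the methoxy group) are far more reactive than C2 or C6 and should take up the two equivalents.

Step 3
Reactants: 4 3,5-dibromo-7-methoxy-1H-indol-4-amine
Product: 5 3,5-dibromo-7-methoxy-1-tosyl-1H-indol-4-amine
Conditions: NaH (1.1 equiv), DMF, 0 °C; TsCl (1.1 equiv), 0 °C to rt
Reagents that add atoms: p-toluenesulfonyl chloride, Cc1ccc(cc1)S(Cl)(=O)=O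
Why: N-sulfonylation of the sodium indolide: NaH removes only the much more acidic N1–H, and the C4 amine, flanked by two bromines and weakly nucleophilic, should stay free; the sulfonyl group makes the 3-bromoindole stable to the hot acid of step 4.

Step 4
Reactants: 5 3,5-dibromo-7-methoxy-1-tosyl-1H-indol-4-amine; 6 6,7-dihydrobenzofuran-4(5H)-one
Product: 8 1-(3,5-dibromo-7-methoxy-1-tosyl-1H-indol-4-yl)-6,7-dihydro-1H-indol-4(5H)-one, via ring-opened enaminone aldehyde 7 (not isolated)
Conditions: 6 (3 equiv), TsOH·H2O (0.3 equiv), AcOH, 120 °C, sealed tube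
Reagents that add atoms: none
Why: Acid activates the vinylogous ester of 6 so that the C4 amine of 5 adds at C7a; cleavage of C7a–O1 opens the furan to enaminone aldehyde 7, whose nitrogen attacks the aldehyde carbon in a 5-exo-trig closure, and loss of water aromatises the new pyrrole (N1'–C7a' and N1'–C2' formed, five-membered ring of ring B closed). The closest known reaction type is the amine-induced furan-to-pyrrole exchange of 4-oxo-tetrahydrobenzofurans, an addition, ring-opening and Paal–Knorr-type ring-closure sequence. No stereocenter is created; the hindered C4–N1' axis arises as a racemate. The selectivity needed is attack at C7a instead of condensation at the C4' carbonyl: that carbonyl is deactivated as a vinylogous ester and any imine formed there reverts in the wet acid, whereas pyrrole formation is irreversible. Ring A offers no competing nucleophile because N1 is sulfonylated and C3 is brominated. Should water first open the furan to the 1,4-dicarbonyl compound, its Paal–Knorr condensation with 5 converges on the same product.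

Step 5
Reactants: 8 1-(3,5-dibromo-7-methoxy-1-tosyl-1H-indol-4-yl)-6,7-dihydro-1H-indol-4(5H)-one
Product: 9 2-bromo-1-(3,5-dibromo-7-methoxy-1-tosyl-1H-indol-4-yl)-6,7-dihydro-1H-indol-4(5H)-one
Conditions: NBS (1.0 equiv), THF, −78 to 0 °C, dark
Reagents that add atoms: N-bromosuccinimide, O=C1CCC(=O)N1Br
Why: Electrophilic substitution of a 3-acylpyrrole: C2' is the free α-carbon not conjugated to the C4' carbonyl, whereas C3' is a β-carbon next to the acyl-bearing C3a', and ring A is deactivated by two bromines and the sulfonyl group, so one equivalent of NBS should go to C2'.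

Step 6
Reactants: 9 2-bromo-1-(3,5-dibromo-7-methoxy-1-tosyl-1H-indol-4-yl)-6,7-dihydro-1H-indol-4(5H)-one
Product: 10 2,5-dibromo-1-(3,5-dibromo-7-methoxy-1-tosyl-1H-indol-4-yl)-6,7-dihydro-1H-indol-4(5H)-one (C5' unassigned, racemic)
Conditions: CuBr2 (2.2 equiv), EtOAc/CHCl3 (1:1), reflux
Reagents that add atoms: copper dibromide, Br[Cu]Br
Why: CuBr2-mediated α-bromination of a ketone through its copper-bound enol: C5' is the only enolisable α-carbon (C3a' bears no hydrogen) and the already brominated acylpyrrole is too deactivated for further ring substitution; the C5' stereocenter is formed without control and is erased in step 8.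

Step 7
Reactants: 10 2,5-dibromo-1-(3,5-dibromo-7-methoxy-1-tosyl-1H-indol-4-yl)-6,7-dihydro-1H-indol-4(5H)-one
Product: 11 2,5-dibromo-1-(3,5-dibromo-7-methoxy-1-tosyl-1H-indol-4-yl)-4,5,6,7-tetrahydro-1H-indol-4-ol (mixture of diastereomers)
Conditions: NaBH4 (1.5 equiv), CeCl3·7H2O (1.0 equiv), MeOH/THF, −20 to 0 °C
Reagents that add atoms: none
Why: Luche-type hydride reduction: CeCl3 activates the weakly electrophilic acylpyrrole carbonyl, the α-bromine raises its reactivity further, and the cold, nearly neutral medium should prevent epoxide closure; the C4' and C5' stereocenters arise without control, which is harmless because both carbons become sp2 in step 8.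

Step 8
Reactants: 11 2,5-dibromo-1-(3,5-dibromo-7-methoxy-1-tosyl-1H-indol-4-yl)-4,5,6,7-tetrahydro-1H-indol-4-ol
Product: 13 2,5-dibromo-1-(3,5-dibromo-7-methoxy-1-tosyl-1H-indol-4-yl)-1H-indole, via vinyl bromide diene 12 (not isolated)
Conditions: TsOH·H2O (5 mol %), toluene, 4 Å MS, 50 °C; then DDQ (1.2 equiv), rt
Reagents that add atoms: none
Why: Acid-catalysed E1 dehydration through the nitrogen-stabilised C4' cation, which can lose only H5' and so gives the 5'-bromo-6',7'-dihydroindole 12 (the pyrrole counterpart of the 2-bromo-1-tetralol to 3-bromo-1,2-dihydronaphthalene conversion), followed in the same flask by DDQ dehydrogenation (hydride abstraction at C7', proton loss at C6') to the aromatic 2',5'-dibromoindole.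

Step 9
Reactants: 13 2,5-dibromo-1-(3,5-dibromo-7-methoxy-1-tosyl-1H-indol-4-yl)-1H-indole
Product: 14 3,5-dibromo-4-(2,5-dibromo-1H-indol-1-yl)-7-methoxy-1H-indole (target)
Conditions: KOH (5 equiv), MeOH/THF (1:1), 50 °C; then NH4Cl aq
Reagents that add atoms: none
Why: Nucleophilic cleavage of an N-sulfonylindole by attack at sulfur, with the 3-bromoindolide as a good leaving group and steric strain against the 7-methoxy group helping; the four C–Br bonds on electron-rich rings should be inert to hydroxide and methoxide at this temperature.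

Compound list
1 | 4-bromo-7-methoxy-1H-indole | COc1ccc(Br)c2cc[nH]c12 | starting material
2 | N-(diphenylmethylidene)-7-methoxy-1H-indol-4-amine | COc1ccc(N=C(c3ccccc3)c3ccccc3)c2cc[nH]c12 | intermediate
3 | 7-methoxy-1H-indol-4-amine | COc1ccc(N)c2cc[nH]c12 | intermediate
4 | 3,5-dibromo-7-methoxy-1H-indol-4-amine | COc1cc(Br)c(N)c2c(Br)c[nH]c12 | intermediate
5 | 3,5-dibromo-7-methoxy-1-tosyl-1H-indol-4-amine | COc1cc(Br)c(N)c2c(Br)cn(S(=O)(=O)c3ccc(C)cc3)c12 | intermediate
6 | 6,7-dihydrobenzofuran-4(5H)-one | O=C1CCCc2occc21 | starting material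
7 | 2-{2-[(3,5-dibromo-7-methoxy-1-tosyl-1H-indol-4-yl)amino]-6-oxocyclohex-1-en-1-yl}acetaldehyde | COc1cc(Br)c(NC2=C(CC=O)C(=O)CCC2)c2c(Br)cn(S(=O)(=O)c3ccc(C)cc3)c12 | intermediate
8 | 1-(3,5-dibromo-7-methoxy-1-tosyl-1H-indol-4-yl)-6,7-dihydro-1H-indol-4(5H)-one | COc1cc(Br)c(-n2ccc3c2CCCC3=O)c2c(Br)cn(S(=O)(=O)c3ccc(C)cc3)c12 | intermediate
9 | 2-bromo-1-(3,5-dibromo-7-methoxy-1-tosyl-1H-indol-4-yl)-6,7-dihydro-1H-indol-4(5H)-one | COc1cc(Br)c(-n2c(Br)cc3c2CCCC3=O)c2c(Br)cn(S(=O)(=O)c3ccc(C)cc3)c12 | intermediate
10 | 2,5-dibromo-1-(3,5-dibromo-7-methoxy-1-tosyl-1H-indol-4-yl)-6,7-dihydro-1H-indol-4(5H)-one (C5' unassigned) | COc1cc(Br)c(-n2c(Br)cc3c2CCC(Br)C3=O)c2c(Br)cn(S(=O)(=O)c3ccc(C)cc3)c12 | intermediate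
11 | 2,5-dibromo-1-(3,5-dibromo-7-methoxy-1-tosyl-1H-indol-4-yl)-4,5,6,7-tetrahydro-1H-indol-4-ol (diastereomer mixture) | COc1cc(Br)c(-n2c(Br)cc3c2CCC(Br)C3O)c2c(Br)cn(S(=O)(=O)c3ccc(C)cc3)c12 | intermediate
12 | 2,5-dibromo-1-(3,5-dibromo-7-methoxy-1-tosyl-1H-indol-4-yl)-6,7-dihydro-1H-indole | COc1cc(Br)c(-n2c(Br)cc3c2CCC(Br)=C3)c2c(Br)cn(S(=O)(=O)c3ccc(C)cc3)c12 | intermediate
13 | 2,5-dibromo-1-(3,5-dibromo-7-methoxy-1-tosyl-1H-indol-4-yl)-1H-indole | COc1cc(Br)c(-n2c(Br)cc3cc(Br)ccc32)c2c(Br)cn(S(=O)(=O)c3ccc(C)cc3)c12 | intermediate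
14 | 3,5-dibromo-4-(2,5-dibromo-1H-indol-1-yl)-7-methoxy-1H-indole | COc1cc(Br)c(-n2c(Br)cc3cc(Br)ccc32)c2c(Br)c[nH]c12 | target

Total step count: 9 steps.
Longest linear sequence: 9 steps (1 to 14); compound 6 enters at step 4.

Steps most likely to fail

Step 4. The doubly flanked, weakly basic C4 amine may add too slowly at C7a, so that acid-induced self-condensation of the furanone takes over or the sequence stalls before ring closure. The fallback sets out from 5 and builds ring B in two stages. Condensation of 5 with cyclohexane-1,3-dione (TsOH·H2O cat., toluene, Dean–Stark) should give the enaminone 3-[(3,5-dibromo-7-methoxy-1-tosyl-1H-indol-4-yl)amino]cyclohex-2-en-1-one F1. Annulation with aqueous chloroacetaldehyde (NaHCO3, EtOH, 60 °C, then a trace of acid) then proceeds by C-alkylation at the enaminone α-carbon, intramolecular N-closure and dehydration, and comes back to the route at 8. The hindered nitrogen then has to react only with an activated vinylogous acid and afterwards close a ring intramolecularly.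

Step 2. The electron-rich aminoindole may be oxidised by NBS (attack at the methoxy-bearing para position, leading on to quinone-imine formation), and the unprotected 3-bromoindole may decompose during isolation. The fallback sets out from imine 2, isolated from step 1 before the acid hydrolysis, and separates the two brominations:
- NBS (1 equiv, THF, −78 °C) should brominate C3 to give 3-bromo-N-(diphenylmethylidene)-7-methoxy-1H-indol-4-amine F2.
- NaH/TsCl gives 3-bromo-N-(diphenylmethylidene)-7-methoxy-1-tosyl-1H-indol-4-amine F3.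
- Aqueous HCl in THF frees 3-bromo-7-methoxy-1-tosyl-1H-indol-4-amine F4.
- NBS (1 equiv, DMF, 0 °C) then brominates C5, ortho to the freed amine, and the sequence comes back at 5.

Each bromination then meets a single activated site, and the free aminoindole is never exposed to NBS.

Step 6. HBr released by CuBr2 may cause migration or loss of the pyrrole bromine, a second bromination at C5' may occur, or enolisation of the vinylogous-amide ketone may be too slow. The fallback sets out from 9 and uses a preformed enol derivative. TMSOTf/Et3N (CH2Cl2, 0 °C) should give the silyl enol ether 2-bromo-1-(3,5-dibromo-7-methoxy-1-tosyl-1H-indol-4-yl)-4-[(trimethylsilyl)oxy]-6,7-dihydro-1H-indole F5. NBS (1.0 equiv, THF, −78 °C) then brominates it at C5' under neutral conditions and comes back at 10.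

Further compounds
F1 | step 4 | 3-[(3,5-dibromo-7-methoxy-1-tosyl-1H-indol-4-yl)amino]cyclohex-2-en-1-one | COc1cc(Br)c(NC2=CC(=O)CCC2)c2c(Br)cn(S(=O)(=O)c3ccc(C)cc3)c12
F2 | step 2 | 3-bromo-N-(diphenylmethylidene)-7-methoxy-1H-indol-4-amine | COc1ccc(N=C(c3ccccc3)c3ccccc3)c2c(Br)c[nH]c12
F3 | step 2 | 3-bromo-N-(diphenylmethylidene)-7-methoxy-1-tosyl-1H-indol-4-amine | COc1ccc(N=C(c3ccccc3)c3ccccc3)c2c(Br)cn(S(=O)(=O)c3ccc(C)cc3)c12
F4 | step 2 | 3-bromo-7-methoxy-1-tosyl-1H-indol-4-amine | COc1ccc(N)c2c(Br)cn(S(=O)(=O)c3ccc(C)cc3)c12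
F5 | step 6 | 2-bromo-1-(3,5-dibromo-7-methoxy-1-tosyl-1H-indol-4-yl)-4-[(trimethylsilyl)oxy]-6,7-dihydro-1H-indole | COc1cc(Br)c(-n2c(Br)cc3c2CCC=C3O[Si](C)(C)C)c2c(Br)cn(S(=O)(=O)c3ccc(C)cc3)c12
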